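## Structural features

The target is a C40 carotenoid tetraol. An all-E octaene chain (C7=C8 to C9'=C10', methyls on C9, C13, C13', C9') joins ring A to a hexahydrobenzofuran made of carbocyclic ring B (C1'–C6') and dihydrofuran ring C (O, C5', C6'=C7', C8'). Ring A is a cyclohexane with a secondary C3 hydroxyl and tertiary hydroxyls on C5 and C6. In ring A, C5 and C6 are adjacent (cis-diol, chain on C6 trans to both hydroxyls) and C3 is 1,3 to C5 with its hydroxyl trans to O5. Ring B repeats this 1,3-trans O/O pattern at C3'/C5' in the same absolute sense (3S,5R and 3'S,5'R), so one enantiopure ring-B intermediate can serve both ends. C8' is an isolated, doubly allylic ether carbon whose chain is trans to the C5' methyl. Fragile groups are the tertiary polyenylic C6–OH (acid ionisation, then capture by O5 or O3), the C8'–O bond (acid-epimerisable), the polyene (light, oxygen, E/Z drift) and the β-acyloxy ketone intermediates (elimination). The real difficulties are C8', which has no neighbouring stereocentre; the cis-5,6-diol; and joining two different acid-labile ends to the C10 centre. The key step uses the ring B/C fusion: the methylene C6', between quaternary C1' and C5', is bonded to C7', and C7' is tied through C8' to the oxygen on C5'. That is the connectivity of a γ-lactone formed when an acetate-derived carbene on O5' inserts into C6'–H of a plain cyclohexyl ester.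

## Logic of the disconnections

38 is cut at the C11=C12 double bond into 28 and 36 (Wittig retron). The cut lets the acid-labile triol end enter last, as an aldehyde made under neutral conditions. The gain is a C25 + C15 division with every stereocentre in place. The forward step must run with four free hydroxyls in base, and its Z isomer 37 must relax thermally to the E chain.

28 is cut at C11'=C12' into 24 and 27, so the second end group is also an aldehyde and the symmetric C10 centre carries both phosphorus groups. 27 goes back through 26 to purchasable 25. The gain is that neither sensitive end sees acidic salt formation. The demand is single olefination of a reagent with two identical ends (excess 27, limiting base).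

24 is traced through 23 to 22 (oxidation level and ester removal only), and 22 is cut at C8'–C9' into 17 and 21. C8' is an acetal carbon in 17, so the bond can be made by an alkenyl nucleophile on an oxocarbenium ion, with the E C9'=C10' geometry built into 21. The gain is a bicyclic C11 core plus a C4 unit. The demands are attack at C8' and not C6', preference for the face anti to the C5' methyl, and retention of alkene geometry. 21 goes back through 20 and 19 to 18 by syn borylation of the alkyne.

17 comes from 16 and 16 from 15: C8' is returned to the lactone oxidation level, which makes the butenolide the real target for rings B and C. The demand is a reduction that stops at the lactol.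

36 is traced to 35 and then to 34, in which C7=C8 is an alkyne; 34 is cut at C6–C7 into 31 and 32. 31 is a non-enolisable ketone whose axial α-silyloxy group fixes the face of attack, and 32 brings C7–C11 with the 9E double bond ready-made. The gain is that ring A stereochemistry reduces to that of a 2-oxycyclohexanone. The demands are axial attack anti to the C5 oxygen at a ketone between two quaternary carbons, and hydroxyl-directed trans reduction of the alkyne.

31 is the silyl ether of 30, and 30 is what remains of 15 when C6=C7 is cleaved (C7 and C8 leave, C6 becomes the ketone). Both halves converge here on one intermediate, because 15 already holds the C3/C5 array ring A needs. The demand is oxidative cleavage of an electron-poor alkene and release of the tertiary hydroxyl without loss of the pivalate.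

15 is the dehydrogenation product of 13 (the C6' centre of 13 is deliberately transient). 13 is cut at C6'–C7' to 12: the lactone opens to an O-bound carbene that inserts into C6'–H. The gain is one ring and one C–C bond from a monocyclic tertiary ester. The demand is insertion at the C6' methylene and not at C4', C3' or the C5' methyl.

12 goes back through 11 to 9 and 10 (ester and diazo formation). 9 is cut at C5'–CH3 into 7 and 8, because equatorial addition to this ketone gives the axial tertiary oxygen trans to O3' that both rings need. 7 is the ester of 6, whose single stereocentre comes from enantioselective β-functionalisation of 4; 4 comes from 1 through 2. The demands are high enantioselectivity at C3' and addition without enolisation or β-elimination.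

## Other disconnections considered

Alternative 1: The cut is at C9–CH3 and C10–C11 of the ring-A half. Forward, Me3Al with Cp2ZrCl2 adds methyl and aluminium syn across the terminal alkyne of the ring-A enyne A1 (one C=C and one C≡C, so an enyne and not a dienyne). The alkenylalane is then coupled with the iodo dienoate A2 under Pd(PPh3)4/ZnCl2 to give the silylated C20 tetraenoate A3.
- In its favour: syn carbometalation fixes the 9E geometry and the coupling is stereoretentive, so A3 is all-E by construction and is a robust ester.
- Against it here: all three hydroxyls must be silylated to survive the Lewis-acidic alane, and the ionisable allylic C6–O bond sits next to the reacting enyne. A1 must still come from addition to the same α-silyloxy ketone as in the chosen plan, so the ring-A stereochemical problem is unchanged. A C20 + C20 union would also need a phosphonium salt on one sensitive half.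
- Comparison: on alkene geometry the alternative is the better plan, since it has no Wittig E/Z mixture at C11=C12. On mechanism the two are equal, both resting on directed additions to an alkyne. On step economy the chosen plan is better, because 32 supplies the C9 methyl and the 9E bond ready-made.

Alternative 2: The cut is at O–C5' of ring C. Forward, a chiral amine–thiourea or phosphoric acid directs the primary hydroxyl of the prochiral quinol A4 onto one of two enantiotopic enone β-carbons, giving the cis-fused ether enone A5.
- In its favour: one catalytic step makes ring C and the quaternary C5' from achiral material, with no diazo compound.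
- Against it here: oxa-Michael addition to a β,β-disubstituted enone is reversible and makes a crowded C–O centre. A5 is also far from the target: C1' lacks one methyl, C3' is a ketone, C6' is a carbinol that must be dehydrated towards C7', C8' is a saturated CH2 that must be oxidised before C9' can be attached, and C8' stereochemistry is untouched.
- Comparison: on setting C5' directly by catalyst control the alternative is the better plan (the chosen plan relays C5' from C3'). In closing ring C in a single event the two are equal. On step economy, and on what it offers for ring A (nothing), it is clearly weaker.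

Alternative 3: The cut is at O–C8'. Forward, AgNO3 (or Ph3PAuCl/AgOTf) activates the allene of the C15 allenic carbinol A6 and the tertiary C5' hydroxyl adds to C8' in a 5-endo sense, giving the furanoid allylic alcohol A7.
- In its favour: the substituents on C8' keep their side of the forming ring, so the allene axis sets C8' directly. This is the one stereocentre the chosen plan leaves to facial bias. A7 is the silyl ether of 23, so the routes would merge cleanly, and the step is atom-economic and neutral.
- Against it here: A6 must be made as a single axial isomer, typically by SN2' hydride opening of a propargylic epoxide several steps upstream. Silver or gold salts can scramble an allene axis before cyclisation. The tertiary dienylic system can ionise.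
- Comparison: on C8' control the alternative is the better plan. In the ring-closing bond count the two are equal (one bond, one ring). On precursor access and step economy the chosen plan is better, because 15 feeds both halves of the target and A6 serves only one.

Key step: step 8

Assumption (numbering): carotenoid locants are used; ring A is C1–C6, ring B is C1'–C6', ring C is O/C5'/C6'/C7'/C8'; the target is the all-E (3S,5R,6S,3'S,5'R,8'R) isomer.
Assumption (supply): 1, 8, 10, 18, 25 and 32 are taken as purchasable.
Remark (structure): 13 is the 3,3a-dihydro derivative of loliolide pivalate (6',7'-dihydro in carotenoid locants); C7a is quaternary, so a 7,7a-dihydro name cannot apply. Insertion into the C5' methyl of 12 would close a five-membered spiro lactone, not a four-membered ring, so it counts as a competing site.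

Step 1
Reactants: 1 dimedone (5,5-dimethylcyclohexane-1,3-dione)
Product: 2 3-isobutoxy-5,5-dimethylcyclohex-2-en-1-one
Conditions: i-BuOH, TsOH·H2O (cat.), toluene, reflux, Dean–Stark
Reagents that add atoms: 2-methylpropan-1-ol, CC(C)CO
Why: Acid-catalysed condensation of the enolised 1,3-dione with the alcohol gives the vinylogous ester, driven by azeotropic removal of water; no stereocentre is involved.

Step 2
Reactants: 2 3-isobutoxy-5,5-dimethylcyclohex-2-en-1-one
Product: 4 5,5-dimethylcyclohex-2-en-1-one, via 3-isobutoxy-5,5-dimethylcyclohex-2-en-1-ol 3 (not isolated)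
Conditions: LiAlH4, Et2O, 0 °C; then 2 M HCl, rt
Reagents that add atoms: none
Why: 1,2-Hydride reduction gives allylic alcohol 3, whose enol ether hydrolyses in acid with loss of water to the transposed enone (reduction–hydrolysis of a 3-alkoxy enone).

Step 3
Reactants: 4 5,5-dimethylcyclohex-2-en-1-one
Product: 6 (S)-3-hydroxy-5,5-dimethylcyclohexanone, via (S)-3-(pinacolboryl)-5,5-dimethylcyclohexanone 5 (not isolated)
Conditions: CuCl (3 mol %), NaOt-Bu (3 mol %), (R)-1-[(SP)-2-(diphenylphosphino)ferrocenyl]ethyldicyclohexylphosphine (3 mol %), B2pin2, MeOH, THF, rt; then NaBO3·4H2O, THF/H2O, rt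
Reagents that add atoms: sodium perborate (hydroxyl oxygen of 6), [Na+].[O-]OB=O; bis(pinacolato)diboron (boryl group of intermediate 5 only), CC1(C)OB(OC1(C)C)B1OC(C)(C)C(C)(C)O1
Why: Enantioselective copper-catalysed conjugate borylation (boryl-copper 1,4-addition, protonation of the copper enolate by MeOH) sets C3', and perborate replaces boron by oxygen with retention. The ligand antipode that gives the S alcohol is used (the enantiomeric ligand if the sense is opposite), and crystalline 15 offers a later point for raising the enantiomeric purity.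

Step 4
Reactants: 6 (S)-3-hydroxy-5,5-dimethylcyclohexanone
Product: 7 (S)-3,3-dimethyl-5-oxocyclohexyl pivalate
Conditions: PivCl, pyridine, DMAP (cat.), CH2Cl2, 0 °C
Reagents that add atoms: pivaloyl chloride, CC(C)(C)C(Cl)=O
Why: Acylation of the secondary alcohol under mild base at low temperature, which keeps the β-acyloxy ketone from eliminating. The pivalate has no α-hydrogen, resists the bases used later, and will deactivate C4'–H and C3'–H in step 8.

Step 5
Reactants: 7 (S)-3,3-dimethyl-5-oxocyclohexyl pivalate; 8 methylmagnesium bromide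
Product: 9 (1S,3S)-3-hydroxy-3,5,5-trimethylcyclohexyl pivalate
Conditions: CeCl3 (anhydrous), MeMgBr, THF, −78 °C; aq. NH4Cl
Reagents that add atoms: none
Why: 1,2-Addition of the weakly basic organocerium reagent avoids enolisation and β-elimination of the pivalate. The pivalate sits equatorial and the axial C1' methyl blocks the axial trajectory, so methyl enters equatorially and C5' forms with an axial hydroxyl trans to the C3' ester (3,3,5-trimethylcyclohexanone-type control).

Step 6
Reactants: 9 (1S,3S)-3-hydroxy-3,5,5-trimethylcyclohexyl pivalate; 10 bromoacetyl bromide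
Product: 11 (1S,3S)-3-(bromoacetoxy)-3,5,5-trimethylcyclohexyl pivalate
Conditions: BrCH2COBr, PhNMe2, CH2Cl2, 0 °C → rt
Reagents that add atoms: none
Why: Esterification of the hindered tertiary alcohol by a small, very reactive acyl bromide; the weakly nucleophilic aniline base takes up HBr without displacing the α-bromide.

Step 7
Reactants: 11 (1S,3S)-3-(bromoacetoxy)-3,5,5-trimethylcyclohexyl pivalate
Product: 12 (1S,3S)-3-(diazoacetoxy)-3,5,5-trimethylcyclohexyl pivalate
Conditions: TsNHNHTs, DBU, THF, 0 °C
Reagents that add atoms: N,N'-ditosylhydrazine, Cc1ccc(cc1)S(=O)(=O)NNS(=O)(=O)c1ccc(C)cc1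
Why: N-Alkylation of the hydrazine by the α-bromo ester and two base-induced sulfinate eliminations give the diazoacetate (known diazoacetate synthesis from bromoacetates), under conditions a tertiary ester and the pivalate tolerate.

Step 8
Reactants: 12 (1S,3S)-3-(diazoacetoxy)-3,5,5-trimethylcyclohexyl pivalate
Product: 13 (3aS,6S,7aR)-4,4,7a-trimethyl-2-oxooctahydro-1-benzofuran-6-yl pivalate (3,3a-dihydrololiolide pivalate)
Conditions: Rh2(OAc)4 (1 mol %), CH2Cl2, reflux, slow addition of 12 by syringe pump at high dilution
Reagents that add atoms: none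
Why: Rh2(OAc)4 expels N2 from 12 to give an electrophilic rhodium acyl-carbenoid, which inserts into a C–H bond through a concerted, asynchronous three-centre transition state with hydride-like character at the reacting carbon; the closest known reaction type is the dirhodium-catalysed intramolecular C–H insertion of alkyl diazoacetates, tertiary esters included, to γ-butyrolactones. The ring closes in the five-membered mode (insertion at the carbon β to the ester oxygen), forming C6'–C7' and the lactone that becomes ring C. The equatorial pivalate locks the chair with the ester oxygen axial on C5', so only the equatorial C6'–H (gauche to oxygen) is within reach while the axial one is antiperiplanar; the new C6' centre is therefore fixed by the ring fusion as cis (3aS) and is erased in step 9. Three other sites could compete: the C4' methylene and the C3' methine, both deactivated inductively by the pivalate, and the C5' methyl, whose insertion would also close a five-membered (spiro) lactone but involves a primary C–H bond, intrinsically far less reactive than a secondary one. Carbene dimerisation is held back by slow addition at high dilution. A less electrophilic carboxamidate such as Rh2(NHCOMe)4 is the tuning handle if methyl or C4' insertion shows.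

Step 9
Reactants: 13 (3aS,6S,7aR)-4,4,7a-trimethyl-2-oxooctahydro-1-benzofuran-6-yl pivalate
Product: 15 (6S,7aR)-4,4,7a-trimethyl-2-oxo-2,4,5,6,7,7a-hexahydro-1-benzofuran-6-yl pivalate (loliolide pivalate), via 3-phenylselanyl lactone 14 (not isolated)
Conditions: LiN(i-Pr)2, THF, −78 °C; PhSeBr; then AcOH, 30% H2O2, 0 °C → rt
Reagents that add atoms: phenylselanyl bromide (selenium of intermediate 14 only), Br[Se]c1ccccc1
Why: α-Selenenylation of the lactone enolate on the convex face places selenium cis to H–C6', the only β-hydrogen, so oxidation and selenoxide syn-elimination can give only the endocyclic butenolide. The pivalate has no acidic hydrogen, and the transient C6' centre is removed as planned.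

Step 10
Reactants: 15 loliolide pivalate
Product: 16 (6S,7aR)-4,4,7a-trimethyl-2,4,5,6,7,7a-hexahydro-1-benzofuran-2,6-diol (lactol; both C2 epimers)
Conditions: i-Bu2AlH (3.5 equiv), CH2Cl2, −78 °C; MeOH; aq. potassium sodium tartrate
Reagents that add atoms: none
Why: At −78 °C hydride adds 1,2 to the butenolide and stops at the aluminium hemiacetal, and the pivalate is cleaved reductively in the same operation. C5' is quaternary, so the lactol cannot aromatise to a furan.

Step 11
Reactants: 16 lactol diol
Product: 17 (6S,7aR)-4,4,7a-trimethyl-2,4,5,6,7,7a-hexahydro-1-benzofuran-2,6-diyl diacetate (both C2 epimers)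
Conditions: Ac2O, pyridine, DMAP (cat.), CH2Cl2, 0 °C → rt
Reagents that add atoms: acetic anhydride, CC(=O)OC(C)=O
Why: Acetylation turns the lactol hydroxyl into a leaving group for ionisation and protects O3' as an ester that leaves together with the C11' acetate in step 16; both C8' epimers give the same cation.

Step 12
Reactants: 18 but-2-yn-1-ol
Product: 19 (Z)-3-(4,4,5,5-tetramethyl-1,3,2-dioxaborolan-2-yl)but-2-en-1-ol
Conditions: CuCl (10 mol %), PCy3 (12 mol %), NaOt-Bu (15 mol %), B2pin2, MeOH, toluene, rt
Reagents that add atoms: bis(pinacolato)diboron, CC1(C)OB(OC1(C)C)B1OC(C)(C)C(C)(C)O1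
Why: Copper-catalysed borylcupration of the propargylic alcohol is syn and places boron on the carbon remote from oxygen; protonation of the alkenylcopper by MeOH fixes CH3 cis to CH2OH, the geometry needed for an E C9'=C10' bond.

Step 13
Reactants: 19 (Z)-3-(pinacolboryl)but-2-en-1-ol
Product: 20 (Z)-3-(4,4,5,5-tetramethyl-1,3,2-dioxaborolan-2-yl)but-2-en-1-yl acetate
Conditions: Ac2O, Et3N, DMAP (cat.), CH2Cl2, 0 °C
Reagents that add atoms: acetic anhydride, CC(=O)OC(C)=O
Why: Acetylation keeps the allylic oxygen from acting as an O-nucleophile in step 15; the ester is removed in step 16 along with the C3' acetate.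

Step 14
Reactants: 20 (Z)-3-(pinacolboryl)but-2-en-1-yl acetate
Product: 21 potassium (Z)-(4-acetoxybut-2-en-2-yl)trifluoroborate
Conditions: KHF2, MeOH/H2O, rt
Reagents that add atoms: potassium hydrogen difluoride, [K+].F[H-]F
Why: Fluoride exchange on boron gives the air-stable trifluoroborate, the form that BF3 activates for C–C bond formation; the alkene geometry is untouched.

Step 15
Reactants: 17 lactol diacetate; 21 potassium (Z)-(4-acetoxybut-2-en-2-yl)trifluoroborate
Product: 22 (2E)-3-[(2R,6S,7aR)-6-acetoxy-4,4,7a-trimethyl-2,4,5,6,7,7a-hexahydro-1-benzofuran-2-yl]but-2-en-1-yl acetate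
Conditions: BF3·OEt2, MeCN, −40 → 0 °C
Reagents that add atoms: none
Why: BF3 ionises the allylic lactol acetate to a planar oxocarbenium ion (no β-hydrogen to lose, since C5' and C1' are quaternary) and activates the trifluoroborate, whose alkenyl group attacks C8' by ipso-substitution with retention of geometry (Ferrier/Petasis-type C-alkenylation of cyclic oxocarbenium ions by organotrifluoroborates); C6' is fully substituted and neopentylic, so attack goes to C8'. The nucleophile should prefer the face anti to the C5' methyl and the axial groups on that side of ring B, which gives 8'R; the 8'S epimer is separable.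

Step 16
Reactants: 22 furanoid C15 diacetate
Product: 23 (2R,6S,7aR)-2-[(2E)-4-hydroxybut-2-en-2-yl]-4,4,7a-trimethyl-2,4,5,6,7,7a-hexahydro-1-benzofuran-6-ol
Conditions: K2CO3 (cat.), MeOH, rt
Reagents that add atoms: none
Why: Carbonate-catalysed transesterification removes both acetates; the dihydrofuran and the alkene geometry are stable to base.

Step 17
Reactants: 23 furanoid C15 diol
Product: 24 (2E)-3-[(2R,6S,7aR)-6-hydroxy-4,4,7a-trimethyl-2,4,5,6,7,7a-hexahydro-1-benzofuran-2-yl]but-2-enal
Conditions: MnO2 (activated), CH2Cl2, rt
Reagents that add atoms: none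
Why: MnO2 oxidises only the primary allylic alcohol; the secondary non-allylic C3' hydroxyl and the ring ether are inert, and the neutral medium leaves C8' untouched.

Step 18
Reactants: 25 (2E,4E,6E)-2,7-dimethylocta-2,4,6-trienedial
Product: 26 (2E,4E,6E)-2,7-dimethylocta-2,4,6-triene-1,8-diol
Conditions: NaBH4, MeOH/CH2Cl2, 0 °C
Reagents that add atoms: none
Why: Borohydride 1,2-reduction of both conjugated aldehydes; the triene geometry is retained.

Step 19
Reactants: 26 (2E,4E,6E)-2,7-dimethylocta-2,4,6-triene-1,8-diol
Product: 27 [(2E,4E,6E)-2,7-dimethylocta-2,4,6-triene-1,8-diyl]bis(triphenylphosphonium) dibromide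
Conditions: PPh3·HBr (2.1 equiv), MeOH, rt
Reagents that add atoms: triphenylphosphine hydrobromide, [Br-].[PH+](c1ccccc1)(c1ccccc1)c1ccccc1
Why: Each allylic alcohol is ionised by HBr and the allylic cation is captured by PPh3 at the primary terminus (standard preparation of polyenyl Wittig salts); this fragment has no sensitive group.

Step 20
Reactants: 24 furanoid C15 aldehyde; 27 C10 bis(phosphonium) dibromide
Product: 28 [(2E,4E,6E,8E,10E)-11-[(2R,6S,7aR)-6-hydroxy-4,4,7a-trimethyl-2,4,5,6,7,7a-hexahydro-1-benzofuran-2-yl]-2,7-dimethyldodeca-2,4,6,8,10-pentaen-1-yl]triphenylphosphonium bromide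
Conditions: 27 (3 equiv), NaOMe (1.0 equiv), CH2Cl2/MeOH, −10 °C → rt, slow addition of 24
Reagents that add atoms: none
Why: Wittig olefination by the mono-ylide of the bis-salt forms C11'=C12'; excess 27, one equivalent of base and slow addition of 24 favour single olefination, and the untouched phosphonium end is the handle for step 26. Any 11'Z isomer is carried on and converges in the final isomerisation.

Step 21
Reactants: 15 loliolide pivalate
Product: 30 (1S,3R)-3-hydroxy-3,5,5-trimethyl-4-oxocyclohexyl pivalate, via glyoxylate keto ester 29 (not isolated)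
Conditions: O3, CH2Cl2/MeOH, −78 °C; Me2S, −78 °C → rt; then K2CO3 (cat.), MeOH, 0 °C
Reagents that add atoms: ozone, [O-][O+]=O
Why: Ozonolysis (Criegee cleavage) of the only C=C removes C7' and C8' and leaves the former C6' as a ketone with the tertiary oxygen acylated as a glyoxylate; this highly activated ester is methanolysed by catalytic carbonate while the pivalate survives. The C3/C5 stereochemistry is inherited unchanged.

Step 22
Reactants: 30 (1S,3R)-3-hydroxy-3,5,5-trimethyl-4-oxocyclohexyl pivalate
Product: 31 (1S,3R)-3,5,5-trimethyl-4-oxo-3-(trimethylsilyloxy)cyclohexyl pivalate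
Conditions: Me3SiOTf, 2,6-lutidine, CH2Cl2, −78 → 0 °C
Reagents that add atoms: trimethylsilyl triflate, C[Si](C)(C)OS(=O)(=O)C(F)(F)F
Why: Silyl triflate with a hindered base silylates the tertiary alcohol; the ketone has no α-hydrogen, so no silyl enol ether can form. The silyl ether prevents chelation and alkoxide-directed delivery in step 23.

Step 23
Reactants: 31 silyloxy ketone; 32 (E)-3-methylpent-2-en-4-yn-1-ol
Product: 34 (1S,3R,4R)-3,4-dihydroxy-4-[(3E)-5-hydroxy-3-methylpent-3-en-1-yn-1-yl]-3,5,5-trimethylcyclohexyl pivalate, via O5-trimethylsilyl adduct 33 (not isolated)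
Conditions: 32 (2.5 equiv), n-BuLi (5.0 equiv), THF, −78 → 0 °C; 31, −78 → −20 °C; aq. NH4Cl; then K2CO3 (cat.), MeOH, 0 °C
Reagents that add atoms: none
Why: 1,2-Addition of the lithium acetylide (alkoxide–acetylide dianion of 32) to a non-enolisable ketone; the chair is locked with the silyloxy group and one C1 methyl axial, so the linear nucleophile enters axially on the opposite face, antiperiplanar to the axial C–O bond, placing the new hydroxyl cis to O5 and the chain trans. Mild methanolysis then removes the silyl group from whichever oxygen carries it.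

Step 24
Reactants: 34 acetylenic triol monopivalate
Product: 35 (1S,2R,4S)-1-[(1E,3E)-5-hydroxy-3-methylpenta-1,3-dien-1-yl]-2,6,6-trimethylcyclohexane-1,2,4-triol
Conditions: NaAlH2(OCH2CH2OMe)2 (6 equiv), THF, 0 °C → rt; aq. potassium sodium tartrate
Reagents that add atoms: none
Why: The C6 alkoxide binds aluminium and delivers hydride intramolecularly to C7, so the alkyne is reduced by trans-hydroalumination to the 7E alkene (known for tertiary propargylic alcohols of this enynol type). The 9E alkene is untouched and the pivalate is reduced off in the same step.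

Step 25
Reactants: 35 ring-A C15 tetraol
Product: 36 (2E,4E)-3-methyl-5-[(1S,2R,4S)-1,2,4-trihydroxy-2,6,6-trimethylcyclohexyl]penta-2,4-dienal
Conditions: MnO2 (activated), acetone, rt
Reagents that add atoms: none
Why: MnO2 oxidises only the primary allylic alcohol; the tertiary allylic C6 hydroxyl cannot be oxidised, the C3 hydroxyl is not allylic, and the neutral medium avoids ionisation at C6.

Step 26
Reactants: 28 C25 phosphonium bromide; 36 ring-A C15 aldehyde
Product: 38 (all-E,3S,5R,6S,3'S,5'R,8'R)-5',8'-epoxy-5,6,5',8'-tetrahydro-β,β-carotene-3,5,6,3'-tetrol (the target), via 11Z isomer 37 (not isolated)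
Conditions: NaOMe, MeOH/CH2Cl2, 0 °C → rt; then EtOH/heptane, 70 °C, N2, dark
Reagents that add atoms: none
Why: Wittig olefination of 36 by the ylide of 28 forms C11=C12 in a basic medium that both end groups tolerate with free hydroxyls. The sterically hindered 11Z (and any 11'Z) isomer relaxes to the all-E chain on gentle heating in the dark, and no stereocentre is touched.

## Compound list

1 | dimedone (5,5-dimethylcyclohexane-1,3-dione) | CC1(C)CC(=O)CC(=O)C1 | starting material
2 | 3-isobutoxy-5,5-dimethylcyclohex-2-en-1-one | CC(C)COC1=CC(=O)CC(C)(C)C1 | intermediate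
3 | 3-isobutoxy-5,5-dimethylcyclohex-2-en-1-ol (racemic, not isolated) | CC(C)COC1=CC(O)CC(C)(C)C1 | intermediate
4 | 5,5-dimethylcyclohex-2-en-1-one | O=C1C=CCC(C)(C)C1 | intermediate
5 | (S)-3-(pinacolboryl)-5,5-dimethylcyclohexanone (not isolated) | CC1(C)C[C@H](B2OC(C)(C)C(C)(C)O2)CC(=O)C1 | intermediate
6 | (S)-3-hydroxy-5,5-dimethylcyclohexanone | CC1(C)C[C@H](O)CC(=O)C1 | intermediate
7 | (S)-3,3-dimethyl-5-oxocyclohexyl pivalate | CC1(C)C[C@H](OC(=O)C(C)(C)C)CC(=O)C1 | intermediate
8 | methylmagnesium bromide | C[Mg]Br | starting material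
9 | (1S,3S)-3-hydroxy-3,5,5-trimethylcyclohexyl pivalate (OH axial, trans to the ester) | C1C(C)(C)C[C@H](OC(=O)C(C)(C)C)C[C@@]1(C)O | intermediate
10 | bromoacetyl bromide | BrCC(Br)=O | starting material
11 | (1S,3S)-3-(bromoacetoxy)-3,5,5-trimethylcyclohexyl pivalate | C1C(C)(C)C[C@H](OC(=O)C(C)(C)C)C[C@@]1(C)OC(=O)CBr | intermediate
12 | (1S,3S)-3-(diazoacetoxy)-3,5,5-trimethylcyclohexyl pivalate | C1C(C)(C)C[C@H](OC(=O)C(C)(C)C)C[C@@]1(C)OC(=O)C=[N+]=[N-] | intermediate
13 | (3aS,6S,7aR)-4,4,7a-trimethyl-2-oxooctahydro-1-benzofuran-6-yl pivalate (cis-fused; 3,3a-dihydrololiolide pivalate) | O=C1C[C@H]2C(C)(C)C[C@H](OC(=O)C(C)(C)C)C[C@@]2(C)O1 | intermediate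
14 | 3-phenylselanyl derivative of 13, selenium cis to H-3a (not isolated) | O=C1[C@H]([Se]c2ccccc2)[C@H]2C(C)(C)C[C@H](OC(=O)C(C)(C)C)C[C@@]2(C)O1 | intermediate
15 | (6S,7aR)-4,4,7a-trimethyl-2-oxo-2,4,5,6,7,7a-hexahydro-1-benzofuran-6-yl pivalate (loliolide pivalate) | O=C1C=C2C(C)(C)C[C@H](OC(=O)C(C)(C)C)C[C@@]2(C)O1 | intermediate
16 | (6S,7aR)-4,4,7a-trimethyl-2,4,5,6,7,7a-hexahydro-1-benzofuran-2,6-diol (C2 epimers) | OC1C=C2C(C)(C)C[C@H](O)C[C@@]2(C)O1 | intermediate
17 | (6S,7aR)-4,4,7a-trimethyl-2,4,5,6,7,7a-hexahydro-1-benzofuran-2,6-diyl diacetate (C2 epimers) | CC(=O)OC1C=C2C(C)(C)C[C@H](OC(C)=O)C[C@@]2(C)O1 | intermediate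
18 | but-2-yn-1-ol | CC#CCO | starting material
19 | (Z)-3-(4,4,5,5-tetramethyl-1,3,2-dioxaborolan-2-yl)but-2-en-1-ol | OC/C=C(\C)B1OC(C)(C)C(C)(C)O1 | intermediate
20 | (Z)-3-(4,4,5,5-tetramethyl-1,3,2-dioxaborolan-2-yl)but-2-en-1-yl acetate | CC(=O)OC/C=C(\C)B1OC(C)(C)C(C)(C)O1 | intermediate
21 | potassium (Z)-(4-acetoxybut-2-en-2-yl)trifluoroborate | CC(=O)OC/C=C(\C)[B-](F)(F)F.[K+] | intermediate
22 | (2E)-3-[(2R,6S,7aR)-6-acetoxy-4,4,7a-trimethyl-2,4,5,6,7,7a-hexahydro-1-benzofuran-2-yl]but-2-en-1-yl acetate | CC(=O)OC/C=C(\C)[C@H]1C=C2C(C)(C)C[C@H](OC(C)=O)C[C@@]2(C)O1 | intermediate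
23 | (2R,6S,7aR)-2-[(2E)-4-hydroxybut-2-en-2-yl]-4,4,7a-trimethyl-2,4,5,6,7,7a-hexahydro-1-benzofuran-6-ol | OC/C=C(\C)[C@H]1C=C2C(C)(C)C[C@H](O)C[C@@]2(C)O1 | intermediate
24 | (2E)-3-[(2R,6S,7aR)-6-hydroxy-4,4,7a-trimethyl-2,4,5,6,7,7a-hexahydro-1-benzofuran-2-yl]but-2-enal | O=C/C=C(\C)[C@H]1C=C2C(C)(C)C[C@H](O)C[C@@]2(C)O1 | intermediate
25 | (2E,4E,6E)-2,7-dimethylocta-2,4,6-trienedial | O=C/C(C)=C/C=C/C=C(C)/C=O | starting material
26 | (2E,4E,6E)-2,7-dimethylocta-2,4,6-triene-1,8-diol | OC/C(C)=C/C=C/C=C(C)/CO | intermediate
27 | [(2E,4E,6E)-2,7-dimethylocta-2,4,6-triene-1,8-diyl]bis(triphenylphosphonium) dibromide | [Br-].[Br-].c1ccccc1[P+](c1ccccc1)(c1ccccc1)C/C(C)=C/C=C/C=C(C)/C[P+](c1ccccc1)(c1ccccc1)c1ccccc1 | intermediate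
28 | [(2E,4E,6E,8E,10E)-11-[(2R,6S,7aR)-6-hydroxy-4,4,7a-trimethyl-2,4,5,6,7,7a-hexahydro-1-benzofuran-2-yl]-2,7-dimethyldodeca-2,4,6,8,10-pentaen-1-yl]triphenylphosphonium bromide | [Br-].c1ccccc1[P+](c1ccccc1)(c1ccccc1)C/C(C)=C/C=C/C=C(C)/C=C/C=C(\C)[C@H]1C=C2C(C)(C)C[C@H](O)C[C@@]2(C)O1 | intermediate
29 | glyoxylate ester of 30 at the tertiary oxygen (not isolated) | O=C1C(C)(C)C[C@H](OC(=O)C(C)(C)C)C[C@@]1(C)OC(=O)C=O | intermediate
30 | (1S,3R)-3-hydroxy-3,5,5-trimethyl-4-oxocyclohexyl pivalate | O=C1C(C)(C)C[C@H](OC(=O)C(C)(C)C)C[C@@]1(C)O | intermediate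
31 | (1S,3R)-3,5,5-trimethyl-4-oxo-3-(trimethylsilyloxy)cyclohexyl pivalate | O=C1C(C)(C)C[C@H](OC(=O)C(C)(C)C)C[C@@]1(C)O[Si](C)(C)C | intermediate
32 | (E)-3-methylpent-2-en-4-yn-1-ol | OC/C=C(C)/C#C | starting material
33 | O5-trimethylsilyl ether of 34 (not isolated) | OC/C=C(C)/C#C[C@]1(O)C(C)(C)C[C@H](OC(=O)C(C)(C)C)C[C@@]1(C)O[Si](C)(C)C | intermediate
34 | (1S,3R,4R)-3,4-dihydroxy-4-[(3E)-5-hydroxy-3-methylpent-3-en-1-yn-1-yl]-3,5,5-trimethylcyclohexyl pivalate (cis-diol, alkynyl trans to both hydroxyls) | OC/C=C(C)/C#C[C@]1(O)C(C)(C)C[C@H](OC(=O)C(C)(C)C)C[C@@]1(C)O | intermediate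
35 | (1S,2R,4S)-1-[(1E,3E)-5-hydroxy-3-methylpenta-1,3-dien-1-yl]-2,6,6-trimethylcyclohexane-1,2,4-triol | OC/C=C(C)/C=C/[C@]1(O)C(C)(C)C[C@H](O)C[C@@]1(C)O | intermediate
36 | (2E,4E)-3-methyl-5-[(1S,2R,4S)-1,2,4-trihydroxy-2,6,6-trimethylcyclohexyl]penta-2,4-dienal | O=C/C=C(C)/C=C/[C@]1(O)C(C)(C)C[C@H](O)C[C@@]1(C)O | intermediate
37 | 11Z isomer of the target (not isolated) | CC(/C=C\C=C(C)\C=C\[C@]1(O)C(C)(C)C[C@H](O)C[C@@]1(C)O)=C\C=C\C=C(C)\C=C\C=C(/C)[C@H]1C=C2C(C)(C)C[C@H](O)C[C@@]2(C)O1 | intermediate
38 | (all-E,3S,5R,6S,3'S,5'R,8'R)-5',8'-epoxy-5,6,5',8'-tetrahydro-β,β-carotene-3,5,6,3'-tetrol | CC(/C=C/C=C(C)/C=C/[C@]1(O)C(C)(C)C[C@H](O)C[C@@]1(C)O)=C\C=C\C=C(C)\C=C\C=C(/C)[C@H]1C=C2C(C)(C)C[C@H](O)C[C@@]2(C)O1 | target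

## Step count and least certain steps

Total step count: 26 (steps 1–26). Longest linear sequence: 16 steps from dimedone (steps 1–11, 15–17, 20, 26). The ring-A line is 15 steps (1–9, 21–26). The side branches are steps 12–14 and 18–19.

Step 8 (key step). The most likely failure is loss of site selectivity, with insertion drifting to the C5' methyl (spiro lactone) or to C4', together with carbene dimerisation. The acceptor-only carbenoid is very reactive and C6'–H is neopentylic. Fallback, from 9 back to 13: acylation of 9 with methyl malonyl chloride and pyridine should give the mixed ester (1S,3S)-3,5,5-trimethyl-3-[(3-methoxy-3-oxopropanoyl)oxy]cyclohexyl pivalate F1. Regitz diazo transfer (p-acetamidobenzenesulfonyl azide, Et3N) should give the diazomalonate F2. Its more discriminating acceptor/acceptor carbenoid (Rh2(OAc)4, benzene, reflux) should insert at C6' to give the 3-methoxycarbonyl lactone F3. Krapcho demethoxycarbonylation (LiCl, wet DMSO, 130 °C) returns to 13.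

Step 15. The most likely failure is poor facial discrimination at C8', because the C5' methyl and the C4' methylene flank the cation almost equally. Slow transfer from the α-branched alkenylboron would add hydrolysis of 17. Fallback, from 17 and 21 back to 22: the same reaction is run and the epimers are separated. The unwanted (2E)-3-[(2S,6S,7aR)-6-acetoxy-4,4,7a-trimethyl-2,4,5,6,7,7a-hexahydro-1-benzofuran-2-yl]but-2-en-1-yl acetate F4 is re-ionised at its doubly allylic C8'–O bond (catalytic BF3·OEt2, CH2Cl2, 0 °C; known acid epimerisation of furanoid C8 centres). The equilibrated mixture is separated again, so that thermodynamic recycling replaces kinetic face selection and the material returns as 22.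

Step 20. The most likely failure is over-reaction: the ylide of 28 competes for 24 and gives double olefination, and the phosphonium salts are hard to separate. Base-induced epimerisation at C8' of 24 is a lesser risk. Fallback, from 23 and 25 back to 28, with reversed polarity at this bond: Appel bromination of the primary allylic alcohol of 23 (CBr4, PPh3, −20 °C) should give (2R,6S,7aR)-2-[(2E)-4-bromobut-2-en-2-yl]-4,4,7a-trimethyl-2,4,5,6,7,7a-hexahydro-1-benzofuran-6-ol F5. PPh3 should give the C15 phosphonium bromide F6. Wittig reaction with excess 25 (NaOMe) should stop at the C25 hydroxy aldehyde F7, since the product aldehyde is less electrophilic than the dialdehyde. NaBH4 should give the C25 diol F8, and PPh3·HBr in MeOH should give 28.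

Step 23. The most likely failure is incomplete addition of the aggregated dianion to a ketone between two quaternary carbons, with pivalate cleavage setting in on warming. Fallback, from 31 and 19 back to 34: the small lithium (trimethylsilyl)acetylide with CeCl3 is added to 31 to give (1S,3R,4R)-4-hydroxy-3,5,5-trimethyl-3-(trimethylsilyloxy)-4-[(trimethylsilyl)ethynyl]cyclohexyl pivalate F9. K2CO3/MeOH removes both silyl groups to give (1S,3R,4R)-4-ethynyl-3,4-dihydroxy-3,5,5-trimethylcyclohexyl pivalate F10. Sonogashira coupling (Pd(PPh3)4, CuI, Et3N) with (E)-3-iodobut-2-en-1-ol F11, made from 19 by iododeboronation with retention (NaOH, I2), forms the C8–C9 bond and gives 34.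

Step 3. The most likely failure is insufficient enantioselection on the gem-dimethyl enone, or partial dehydration of the β-hydroxy ketone back to 4 during oxidation. Fallback, from 4 back to 6: iminium-catalysed nucleophilic epoxidation (9-amino-9-deoxy-epi-quinine trifluoroacetate salt or its quinidine-derived pseudo-enantiomer, aqueous H2O2, dioxane) should give (2S,3S)-2,3-epoxy-5,5-dimethylcyclohexanone F12. Reductive cleavage of the Cα–O bond (PhSeSePh, NaBH4, AcOH, EtOH, or SmI2 in THF/MeOH) then gives 6.

## Further compounds

F1 | step 8 | (1S,3S)-3,5,5-trimethyl-3-[(3-methoxy-3-oxopropanoyl)oxy]cyclohexyl pivalate | C1C(C)(C)C[C@H](OC(=O)C(C)(C)C)C[C@@]1(C)OC(=O)CC(=O)OC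
F2 | step 8 | (1S,3S)-3-[(2-diazo-3-methoxy-3-oxopropanoyl)oxy]-3,5,5-trimethylcyclohexyl pivalate | C1C(C)(C)C[C@H](OC(=O)C(C)(C)C)C[C@@]1(C)OC(=O)C(=[N+]=[N-])C(=O)OC
F3 | step 8 | methyl (3aS,6S,7aR)-4,4,7a-trimethyl-2-oxo-6-(pivaloyloxy)octahydro-1-benzofuran-3-carboxylate (C3 epimers) | O=C1C(C(=O)OC)[C@H]2C(C)(C)C[C@H](OC(=O)C(C)(C)C)C[C@@]2(C)O1
F4 | step 15 | (2E)-3-[(2S,6S,7aR)-6-acetoxy-4,4,7a-trimethyl-2,4,5,6,7,7a-hexahydro-1-benzofuran-2-yl]but-2-en-1-yl acetate | CC(=O)OC/C=C(\C)[C@@H]1C=C2C(C)(C)C[C@H](OC(C)=O)C[C@@]2(C)O1
F5 | step 20 | (2R,6S,7aR)-2-[(2E)-4-bromobut-2-en-2-yl]-4,4,7a-trimethyl-2,4,5,6,7,7a-hexahydro-1-benzofuran-6-ol | BrC/C=C(\C)[C@H]1C=C2C(C)(C)C[C@H](O)C[C@@]2(C)O1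
F6 | step 20 | [(2E)-3-[(2R,6S,7aR)-6-hydroxy-4,4,7a-trimethyl-2,4,5,6,7,7a-hexahydro-1-benzofuran-2-yl]but-2-en-1-yl]triphenylphosphonium bromide | [Br-].c1ccccc1[P+](c1ccccc1)(c1ccccc1)C/C=C(\C)[C@H]1C=C2C(C)(C)C[C@H](O)C[C@@]2(C)O1
F7 | step 20 | (2E,4E,6E,8E,10E)-11-[(2R,6S,7aR)-6-hydroxy-4,4,7a-trimethyl-2,4,5,6,7,7a-hexahydro-1-benzofuran-2-yl]-2,7-dimethyldodeca-2,4,6,8,10-pentaenal | O=C/C(C)=C/C=C/C=C(C)/C=C/C=C(\C)[C@H]1C=C2C(C)(C)C[C@H](O)C[C@@]2(C)O1
F8 | step 20 | (2E,4E,6E,8E,10E)-11-[(2R,6S,7aR)-6-hydroxy-4,4,7a-trimethyl-2,4,5,6,7,7a-hexahydro-1-benzofuran-2-yl]-2,7-dimethyldodeca-2,4,6,8,10-pentaen-1-ol | OC/C(C)=C/C=C/C=C(C)/C=C/C=C(\C)[C@H]1C=C2C(C)(C)C[C@H](O)C[C@@]2(C)O1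
F9 | step 23 | (1S,3R,4R)-4-hydroxy-3,5,5-trimethyl-3-(trimethylsilyloxy)-4-[(trimethylsilyl)ethynyl]cyclohexyl pivalate | C[Si](C)(C)C#C[C@]1(O)C(C)(C)C[C@H](OC(=O)C(C)(C)C)C[C@@]1(C)O[Si](C)(C)C
F10 | step 23 | (1S,3R,4R)-4-ethynyl-3,4-dihydroxy-3,5,5-trimethylcyclohexyl pivalate | C#C[C@]1(O)C(C)(C)C[C@H](OC(=O)C(C)(C)C)C[C@@]1(C)O
F11 | step 23 | (E)-3-iodobut-2-en-1-ol | OC/C=C(\C)I
F12 | step 3 | (2S,3S)-2,3-epoxy-5,5-dimethylcyclohexanone | CC1(C)C[C@@H]2O[C@@H]2C(=O)C1
A1 | alternative 1 | tris-silylated ring-A enyne (5,6-bis-trimethylsilyl, 3-tert-butyldimethylsilyl ether; 7E) | C#C/C=C/[C@]1(O[Si](C)(C)C)C(C)(C)C[C@H](O[Si](C)(C)C(C)(C)C)C[C@@]1(C)O[Si](C)(C)C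
A2 | alternative 1 | ethyl (2E,4E)-5-iodo-3-methylpenta-2,4-dienoate | CCOC(=O)/C=C(C)/C=C/I
A3 | alternative 1 | silylated ring-A C20 tetraenoate (all-E ethyl ester) | CCOC(=O)/C=C(C)/C=C/C=C(C)/C=C/[C@]1(O[Si](C)(C)C)C(C)(C)C[C@H](O[Si](C)(C)C(C)(C)C)C[C@@]1(C)O[Si](C)(C)C
A4 | alternative 2 | 4-hydroxy-4-(2-hydroxyethyl)-3,5-dimethylcyclohexa-2,5-dien-1-one | CC1=CC(=O)C=C(C)C1(O)CCO
A5 | alternative 2 | cis-fused bicyclic ether enone with C5' as in the target | C[C@@]12CC(=O)C=C(C)[C@]1(O)CCO2
A6 | alternative 3 | C15 allenic carbinol (3'-tert-butyldimethylsilyl ether; C9' on the side of C4') | OC/C=C(\C)C=[C@]=C1C(C)(C)C[C@H](O[Si](C)(C)C(C)(C)C)C[C@@]1(C)O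
A7 | alternative 3 | furanoid C15 allylic alcohol (3'-tert-butyldimethylsilyl ether, 8'R) | OC/C=C(\C)[C@H]1C=C2C(C)(C)C[C@H](O[Si](C)(C)C(C)(C)C)C[C@@]2(C)O1
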